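The data stem from a simulated flask with constants of no real substance, noise included.

In this flask D outnumbers E by 15.0 to one, and what to watch on a repeat depends on what that D does.

the same everywhere: X 0.10 M (fed, over 8.0 min); E 0.2 mol%

| run | D | remark | time |
|---|---|---|---|
| Tuesday's | 3 mM | the very flask that is asked about, followed so far |  |
| flask | 3.00 mM |  | 8.0 min |

- Tuesday's (time / min: J / %, X / %): 0.667: 0, 8.5; 1.33: 0, 15.3; 2.00: 0, 23.7; 2.50: 0.8, 27.8

(scatter of a reading: 1 percentage point)

- the average divides the monomer in chains by the number of chains begun, living and dead together
- the numbers in the tables scatter by 1 percentage point (one standard deviation)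
- the earlier runs do not show the number of chains; that part of a forecast is a guess
- percentages count the whole charge, also what has not yet gone in

1. average number of monomer units in a chain (chains begun, living or dead) at 8.0 min
2. part of the X that has reacted at 8.0 min

One chemist holds that D eats X. By 2.50 min the feed has brought 31.2% of the charge, yet X reads 27.8% and J 0.8%. D amounts to 3.00% of the charge, so on this view D takes X one for one, J starts afterwards, and J then grows in proportion to X until X is used.

A second chemist holds that D ends chains. At 2.00 min the gap between feed and X is 1.3 percentage points against a scatter of 1 point, so J may be forming unseen. D could end each chain begun from E 15.0 times over, so J should stop short of the charge.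

Both count one chain per E, which is a guess, since no run shows chains. Here 500 units of X stand per E charged, the chain ceiling, and once E has begun its chains, dp is the ceiling times c. My own reckoning sides with the second chemist: c lags a steady first-order rise, and dp follows from c by the ceiling. What to watch is X plus J against what the feed has brought: a shortfall near 3.00% of the charge would speak for the first chemist.

The forecast gives dp 150 and c 35%, on the ground that “Polymer starts once D is gone”. The flask gives dp 102 and c 20.0%.

    Z + D → L (k = 110 /M/min)
    X + Q → Z + J (k = 39.0 /M/min)
    X + Z → J + Z, rate k3*[Z]*[X] (k = 860 /M/min)
    E → Q (k = 0.500 /min)

The ceiling times c gives 100, and at 8.00 min X 80.0% and J 20.0% sum to the charge, with D at 94.9% of its own; c is 29.9% at 80.0 min. Between 4.00 min and 8.00 min, E fell from 13.5% to 1.83% of its charge while Z fell from 0.0935% to 0.0432% of the X charge. The first chemist's J in proportion to X has its region around 8.00 min in spans short against 2.2 min, the half-life of Z by D alone at that time, which is shorter than the 19 min half-life of X by the step to J; within such a span the uptake of X is pseudo-first-order.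

With 0.5 mol% of E the ceiling is 200, so c of 41.3% means dp 82.5; that flask gives 84.5.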